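**Plan**

- Retrosynthesis: the cyclohexene ring (C1''–C6'', with C1'' the methyl-bearing carbon and C7'' the methyl) is cut at C3''–C4'' and C5''–C6'' (retro-[4+2]). Two hydrogens are then returned to the diene, so the target falls into two prenylchalcones, isobavachalcone (10) and morachalcone A (15).
- Enabling feature: C3''–C2''–C1''(C7'')–C6'' is a dehydrogenated prenyl group on C3' of a 2',4'-dihydroxyaryl ketone, flanked by two phenols (a quinone-methide handle). C4''–C5'' is the Cα–Cβ of a second E-chalcone that carries the same prenylated A ring.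
- Forward: one ketone (5), made from 2,4-dihydroxyacetophenone by C3 iodination, MOM protection and Stille prenylation, is condensed with two aldehydes and deprotected to give 10 and 15.
- Last step: a flavin oxidase dehydrogenates the prenyl group of 10 to the (E)-diene, and an FAD-dependent Diels–Alderase joins it to 15. The cyclohexene is the only ring the route has to build.
- Stereochemistry: all three stereocentres arise in that step. 4'',5''-trans comes from the E enone of 15, 3'',4''-cis from the enzyme-enforced endo mode, and the absolute configuration (3''S,4''R,5''S) from the enzyme pocket.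

Key step: step 10

Assumption: both flavoenzymes are used as recombinant His-tagged proteins and count as catalysts. The target configuration (1S,5S,6R on the cyclohexenyl ring, i.e. 3''S,4''R,5''S) is that of the natural endo (cis,trans) adduct series, which is what the endo-selective Morus Diels–Alderase should deliver.

**Route**

Step 1
Reactants: 1 2,4-dihydroxyacetophenone
Product: 2 1-(2,4-dihydroxy-3-iodophenyl)ethanone
Conditions: I2 (0.4 equiv), HIO3 (0.2 equiv), EtOH/H2O, 35–40 °C
Reagents that add atoms: iodine, II; iodic acid, OI(=O)=O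
Why: Electrophilic aromatic iodination (I2/HIO3) should take place at C3, the position activated by both hydroxyl groups and favoured by the bond fixation of the chelated 2-OH/ketone, with one iodine equivalent in total to keep the 3,5-diiodide down.

Step 2
Reactants: 2 1-(2,4-dihydroxy-3-iodophenyl)ethanone
Product: 3 1-[3-iodo-2,4-bis(methoxymethoxy)phenyl]ethanone
Conditions: NaH (2.2 equiv), MOMCl (2.4 equiv), DMF, 0 °C → rt
Reagents that add atoms: chloromethyl methyl ether (MOMCl), COCCl
Why: Williamson-type O-alkylation of the two phenoxides; the strong base is needed to break the chelate of the 2-OH, and the far less acidic methyl ketone is not deprotonated by the 2.2 equivalents used.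

Step 3
Reactants: 3 1-[3-iodo-2,4-bis(methoxymethoxy)phenyl]ethanone; 4 tributyl(3-methylbut-2-en-1-yl)stannane
Product: 5 1-[2,4-bis(methoxymethoxy)-3-(3-methylbut-2-en-1-yl)phenyl]ethanone
Conditions: Pd(PPh3)4 (10 mol %), DMF, 100 °C
Reagents that add atoms: none
Why: Stille cross-coupling of the aryl iodide with the prenylstannane; the aryl–Pd–(η3-prenyl) intermediate should reductively eliminate at the unhindered primary terminus to give the linear prenyl arene, and ketone and MOM ethers are inert to the neutral conditions.

Step 4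
Reactants: 6 4-hydroxybenzaldehyde
Product: 7 4-(methoxymethoxy)benzaldehyde
Conditions: NaH (1.1 equiv), MOMCl (1.2 equiv), DMF, 0 °C → rt
Reagents that add atoms: chloromethyl methyl ether (MOMCl), COCCl
Why: Williamson-type O-alkylation of the phenoxide masks the phenol, which would otherwise deactivate the aldehyde as its phenoxide in the base-mediated condensation.

Step 5
Reactants: 5 1-[2,4-bis(methoxymethoxy)-3-(3-methylbut-2-en-1-yl)phenyl]ethanone; 7 4-(methoxymethoxy)benzaldehyde
Product: 9 (2E)-1-[2,4-bis(methoxymethoxy)-3-(3-methylbut-2-en-1-yl)phenyl]-3-[4-(methoxymethoxy)phenyl]prop-2-en-1-one, via aldol adduct 8 (not isolated)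
Conditions: KOH (50% aq., excess), EtOH, 0 °C → rt
Reagents that add atoms: none
Why: Claisen–Schmidt condensation; the methyl ketone enolate adds to the non-enolisable aldehyde and the β-hydroxy ketone 8 loses water by E1cB to the thermodynamically favoured E enone.

Step 6
Reactants: 9 (2E)-1-[2,4-bis(methoxymethoxy)-3-(3-methylbut-2-en-1-yl)phenyl]-3-[4-(methoxymethoxy)phenyl]prop-2-en-1-one
Product: 10 isobavachalcone = (2E)-1-[2,4-dihydroxy-3-(3-methylbut-2-en-1-yl)phenyl]-3-(4-hydroxyphenyl)prop-2-en-1-one
Conditions: conc. HCl (10 vol %) in MeOH, rt → 45 °C, short reaction time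
Reagents that add atoms: none
Why: Acid-catalysed acetal exchange with methanol (MOM ether cleavage) frees the three phenols, while the trisubstituted prenyl alkene and the enone should survive dilute acid at moderate temperature.

Step 7
Reactants: 11 2,4-dihydroxybenzaldehyde
Product: 12 2,4-bis(methoxymethoxy)benzaldehyde
Conditions: NaH (2.2 equiv), MOMCl (2.4 equiv), DMF, 0 °C → rt
Reagents that add atoms: chloromethyl methyl ether (MOMCl), COCCl
Why: Williamson-type O-alkylation of both phenoxides, including the chelated 2-OH, gives a non-enolisable, non-ionisable aldehyde for the condensation.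

Step 8
Reactants: 5 1-[2,4-bis(methoxymethoxy)-3-(3-methylbut-2-en-1-yl)phenyl]ethanone; 12 2,4-bis(methoxymethoxy)benzaldehyde
Product: 14 (2E)-1-[2,4-bis(methoxymethoxy)-3-(3-methylbut-2-en-1-yl)phenyl]-3-[2,4-bis(methoxymethoxy)phenyl]prop-2-en-1-one, via aldol adduct 13 (not isolated)
Conditions: KOH (50% aq., excess), EtOH, 0 °C → rt
Reagents that add atoms: none
Why: Claisen–Schmidt condensation as in step 5; E1cB dehydration of the β-hydroxy ketone 13 sets the E geometry of the enone that later becomes the 4'',5''-trans relation.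

Step 9
Reactants: 14 (2E)-1-[2,4-bis(methoxymethoxy)-3-(3-methylbut-2-en-1-yl)phenyl]-3-[2,4-bis(methoxymethoxy)phenyl]prop-2-en-1-one
Product: 15 morachalcone A = (2E)-1-[2,4-dihydroxy-3-(3-methylbut-2-en-1-yl)phenyl]-3-(2,4-dihydroxyphenyl)prop-2-en-1-one
Conditions: conc. HCl (10 vol %) in MeOH, rt → 45 °C, short reaction time, dark
Reagents that add atoms: none
Why: Acid-catalysed acetal exchange (MOM ether cleavage) as in step 6, stopped as soon as the last MOM group has left so that neither the prenyl group nor the 2-hydroxychalcone has time to cyclise.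

Step 10
Reactants: 10 isobavachalcone; 15 morachalcone A
Product: 17 (2E)-1-{3-[(1S,5S,6R)-6-[2,4-dihydroxy-3-(3-methylbut-2-en-1-yl)benzoyl]-5-(2,4-dihydroxyphenyl)-3-methylcyclohex-2-en-1-yl]-2,4-dihydroxyphenyl}-3-(4-hydroxyphenyl)prop-2-en-1-one, via dehydroprenyl diene 16 (not isolated)
Conditions: (i) 10 (ca. 1 mM), immobilised berberine-bridge-enzyme-like FAD-dependent oxidase (moracin C oxidase type), catalase, air, Tris·HCl pH 8.0/5% DMSO, 30 °C, dark; filter off the oxidase, sparge with Ar; (ii) 15 (1.5 equiv), FAD-dependent intermolecular Diels–Alderase (berberine-bridge-enzyme-like pericyclase of Morus alba, endo-selective isoform), same buffer, 37 °C, dark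
Reagents that add atoms: none
Why: Proposed new method: the oxidase half is argued from mechanism, since the 4'-phenolate of 10 (para to the ketone, ionised at pH 8) can push a hydride from the benzylic CH2 of the prenyl group to flavin N5 to give an ortho-quinone methide, and loss of a proton from a terminal methyl then restores the arene as the (E)-3-methylbuta-1,3-dienyl group of 16 while O2 reoxidises the flavin (catalase takes the H2O2 to water); the closest known reaction type is the dehydrogenation by this enzyme class of a prenyl group flanked by two phenols on a 2-arylbenzofuran, not yet shown on a prenylchalcone. The second half is the known reaction class of the Morus FAD-dependent Diels–Alderase, which takes 15 as dienophile and dehydroprenyl phenols as dienes: a concerted, asynchronous intermolecular [4+2] cycloaddition that forms the cyclohexene ring by making C3''–C4'' and C5''–C6'' suprafacially on both partners. The 4'',5''-trans relation is copied from the E enone of 15, the 3'',4''-cis relation comes from the endo transition state (aryl ketone under the diene) imposed by the pocket, and the absolute sense (3''S,4''R,5''S) from the single enone face that the protein leaves open to the diene. Regiochemistry is innate to the substrates, because the CH2 terminus of the 1-aryl-3-methyl diene (largest HOMO coefficient) bonds to the enone β-carbon (largest LUMO coefficient). Cross-selectivity is secured by the order of events and by the substrates: the oxidase never meets 15 because it is filtered off and oxygen is removed before 15 is added, and the Diels–Alderase prefers the chelated 2'-hydroxy enone with the 2,4-dihydroxyphenyl B ring of 15, used in excess, over the enone of 16.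

**Compound list**

1 | 2,4-dihydroxyacetophenone | CC(=O)c1ccc(O)cc1O | starting material
2 | 1-(2,4-dihydroxy-3-iodophenyl)ethanone | CC(=O)c1ccc(O)c(I)c1O | intermediate
3 | 1-[3-iodo-2,4-bis(methoxymethoxy)phenyl]ethanone | CC(=O)c1ccc(OCOC)c(I)c1OCOC | intermediate
4 | tributyl(3-methylbut-2-en-1-yl)stannane | CCCC[Sn](CCCC)(CCCC)CC=C(C)C | starting material
5 | 1-[2,4-bis(methoxymethoxy)-3-(3-methylbut-2-en-1-yl)phenyl]ethanone | CC(=O)c1ccc(OCOC)c(CC=C(C)C)c1OCOC | intermediate
6 | 4-hydroxybenzaldehyde | O=Cc1ccc(O)cc1 | starting material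
7 | 4-(methoxymethoxy)benzaldehyde | COCOc1ccc(C=O)cc1 | intermediate
8 | (±)-3-hydroxy-1-[2,4-bis(methoxymethoxy)-3-(3-methylbut-2-en-1-yl)phenyl]-3-[4-(methoxymethoxy)phenyl]propan-1-one (aldol adduct, not isolated) | COCOc1ccc(C(O)CC(=O)c2ccc(OCOC)c(CC=C(C)C)c2OCOC)cc1 | intermediate
9 | (2E)-1-[2,4-bis(methoxymethoxy)-3-(3-methylbut-2-en-1-yl)phenyl]-3-[4-(methoxymethoxy)phenyl]prop-2-en-1-one | COCOc1ccc(/C=C/C(=O)c2ccc(OCOC)c(CC=C(C)C)c2OCOC)cc1 | intermediate
10 | isobavachalcone, (2E)-1-[2,4-dihydroxy-3-(3-methylbut-2-en-1-yl)phenyl]-3-(4-hydroxyphenyl)prop-2-en-1-one | CC(C)=CCc1c(O)ccc(C(=O)/C=C/c2ccc(O)cc2)c1O | intermediate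
11 | 2,4-dihydroxybenzaldehyde | O=Cc1ccc(O)cc1O | starting material
12 | 2,4-bis(methoxymethoxy)benzaldehyde | COCOc1ccc(C=O)c(OCOC)c1 | intermediate
13 | (±)-3-hydroxy-1-[2,4-bis(methoxymethoxy)-3-(3-methylbut-2-en-1-yl)phenyl]-3-[2,4-bis(methoxymethoxy)phenyl]propan-1-one (aldol adduct, not isolated) | COCOc1ccc(C(O)CC(=O)c2ccc(OCOC)c(CC=C(C)C)c2OCOC)c(OCOC)c1 | intermediate
14 | (2E)-1-[2,4-bis(methoxymethoxy)-3-(3-methylbut-2-en-1-yl)phenyl]-3-[2,4-bis(methoxymethoxy)phenyl]prop-2-en-1-one | COCOc1ccc(/C=C/C(=O)c2ccc(OCOC)c(CC=C(C)C)c2OCOC)c(OCOC)c1 | intermediate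
15 | morachalcone A, (2E)-1-[2,4-dihydroxy-3-(3-methylbut-2-en-1-yl)phenyl]-3-(2,4-dihydroxyphenyl)prop-2-en-1-one | CC(C)=CCc1c(O)ccc(C(=O)/C=C/c2ccc(O)cc2O)c1O | intermediate
16 | (2E)-1-{2,4-dihydroxy-3-[(1E)-3-methylbuta-1,3-dien-1-yl]phenyl}-3-(4-hydroxyphenyl)prop-2-en-1-one (diene, not isolated) | C=C(C)/C=C/c1c(O)ccc(C(=O)/C=C/c2ccc(O)cc2)c1O | intermediate
17 | (2E)-1-{3-[(1S,5S,6R)-6-[2,4-dihydroxy-3-(3-methylbut-2-en-1-yl)benzoyl]-5-(2,4-dihydroxyphenyl)-3-methylcyclohex-2-en-1-yl]-2,4-dihydroxyphenyl}-3-(4-hydroxyphenyl)prop-2-en-1-one | CC(C)=CCc1c(O)ccc(C(=O)[C@H]2[C@@H](c3c(O)ccc(C(=O)/C=C/c4ccc(O)cc4)c3O)C=C(C)C[C@@H]2c2ccc(O)cc2O)c1O | target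

**Step count**

Total steps: 10. Longest linear sequence: 6 (steps 1, 2, 3, 5, 6, 10; equally 1, 2, 3, 8, 9, 10).

**Steps most likely to fail**

1. Step 10 (Proposed new method). The oxidase may fail to abstract hydride from the prenyl CH2 of the electron-poor acyl-resorcinol ring. The quinone methide may also close by oxa-6π electrocyclisation to a 2,2-dimethylchromene instead of losing a methyl proton. In either case no diene reaches the Diels–Alderase. The fallback uses known chemistry only; it sets out from 3 and returns to the route at 17. Iodide 3 is condensed with 7 (KOH, EtOH) through the aldol adduct F1 to the tris-MOM 3'-iodochalcone F2. HCl/MeOH then gives the free 3'-iodo-2',4',4-trihydroxychalcone F3, with no acid-sensitive side chain yet present. Suzuki–Miyaura coupling of F3 with commercial (E)-4,4,5,5-tetramethyl-2-(3-methylbuta-1,3-dien-1-yl)-1,3,2-dioxaborolane (C=C(C)/C=C/B1OC(C)(C)C(C)(C)O1; SPhos–Pd precatalyst, K3PO4, THF/H2O, 40 °C) should give diene 16. The diene is now isolated, kept cold and dark, and incubated with 15 and the Diels–Alderase alone, the established reaction class of that enzyme, to give 17.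

2. Step 9. During the acid exposure needed to cleave four MOM ethers, the freed 2'- or 4'-phenol may add across the prenyl double bond (chroman formation). The fallback moves the prenylation after the deprotection; it sets out from 3 and returns at 15. Iodide 3 is condensed with 12 (KOH, EtOH) through the aldol adduct F4 to the tetrakis-MOM 3'-iodochalcone F5. The MOM groups are removed with HCl/MeOH while no prenyl group is present, giving 3'-iodo-2,4,2',4'-tetrahydroxychalcone F6. A Stille coupling of F6 with 4 (Pd(PPh3)4, DMF, 80 °C), which tolerates free phenols and is run under neutral conditions, then installs the prenyl group last and gives 15.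

3. Step 3. Regiocontrol may be lost in the allyl transfer (γ-coupling to the 1,1-dimethylallyl isomer), and the di-ortho-substituted iodide may undergo protodeiodination through slow transmetalation. The fallback replaces cross-coupling by a sigmatropic prenyl transfer; it sets out from 1 and returns at 5, bypassing steps 1 and 2 as well. The free 4-OH of 1 is alkylated with 3-chloro-3-methylbut-1-yne (K2CO3, KI, acetone, reflux) to give the propargyl ether F7. Lindlar semi-hydrogenation gives the 1,1-dimethylallyl ether F8. Aromatic Claisen rearrangement (PhNEt2, 130 °C), directed to C3 by the bond fixation of the chelated ring, gives 2,4-dihydroxy-3-prenylacetophenone F9. Bis-MOM protection (NaH, MOMCl, DMF) then gives 5.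

**Further compounds**

F1 | step 10 | (±)-3-hydroxy-1-[3-iodo-2,4-bis(methoxymethoxy)phenyl]-3-[4-(methoxymethoxy)phenyl]propan-1-one (aldol adduct, not isolated) | COCOc1ccc(C(O)CC(=O)c2ccc(OCOC)c(I)c2OCOC)cc1
F2 | step 10 | (2E)-1-[3-iodo-2,4-bis(methoxymethoxy)phenyl]-3-[4-(methoxymethoxy)phenyl]prop-2-en-1-one | COCOc1ccc(/C=C/C(=O)c2ccc(OCOC)c(I)c2OCOC)cc1
F3 | step 10 | (2E)-1-(2,4-dihydroxy-3-iodophenyl)-3-(4-hydroxyphenyl)prop-2-en-1-one | O=C(/C=C/c1ccc(O)cc1)c1ccc(O)c(I)c1O
F4 | step 9 | (±)-3-hydroxy-1-[3-iodo-2,4-bis(methoxymethoxy)phenyl]-3-[2,4-bis(methoxymethoxy)phenyl]propan-1-one (aldol adduct, not isolated) | COCOc1ccc(C(O)CC(=O)c2ccc(OCOC)c(I)c2OCOC)c(OCOC)c1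
F5 | step 9 | (2E)-1-[3-iodo-2,4-bis(methoxymethoxy)phenyl]-3-[2,4-bis(methoxymethoxy)phenyl]prop-2-en-1-one | COCOc1ccc(/C=C/C(=O)c2ccc(OCOC)c(I)c2OCOC)c(OCOC)c1
F6 | step 9 | (2E)-1-(2,4-dihydroxy-3-iodophenyl)-3-(2,4-dihydroxyphenyl)prop-2-en-1-one | O=C(/C=C/c1ccc(O)cc1O)c1ccc(O)c(I)c1O
F7 | step 3 | 1-[2-hydroxy-4-(2-methylbut-3-yn-2-yloxy)phenyl]ethanone | CC(=O)c1ccc(OC(C)(C)C#C)cc1O
F8 | step 3 | 1-[2-hydroxy-4-(2-methylbut-3-en-2-yloxy)phenyl]ethanone | CC(=O)c1ccc(OC(C)(C)C=C)cc1O
F9 | step 3 | 1-[2,4-dihydroxy-3-(3-methylbut-2-en-1-yl)phenyl]ethanone | CC(=O)c1ccc(O)c(CC=C(C)C)c1O
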